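**Plan**

- Retrosynthesis first cuts the O7–CH2 ether bond (late alkylation of the free tetraol), then removes the C3–OH bond and the C2–H bond to reach a planar, tribenzylated flavone.
- Ring C of that flavone is cut at C4a–C4, C4–C3 and O1–C2. This is possible because the ketone carbon C4 lies between C4a of ring A and C3 while O1 bridges C8a and C2, so ring C is an ortho-iodophenol (ring A), one CO and an arylacetylene (ring B with C2 and C3).
- Forward: rings A and B are bought as benzyl ethers and armed (iodination; aldehyde-to-alkyne homologation). Ring C closes in one palladium-catalysed three-component carbonylative annulation. C2=C3 is then reduced, C3 is hydroxylated, the benzyl groups are removed and O7 is alkylated last.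
- Stereochemistry: C2 comes from ligand-controlled copper hydride delivery to the flavone (2S flavanone, which is named 2R once C3 carries oxygen). C3 comes from substrate control, the enol ether being oxidised anti to the C2 aryl group (trans, 3R). The E alkene comes from the E-selective SeO2 oxidation of prenyl chloride.

Key step: step 3

**Remarks**

- Assumption: the copper hydride catalyst built on (S)-DTBM-SEGPHOS is taken to deliver hydride to the face of the flavone that gives the 2S flavanone. If the sense of induction is the opposite, the R ligand would be used with no other change.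
- Benzyl ethers are chosen for all three phenols. 3,5-Bis(benzyloxy)phenol is a catalogue compound, which avoids a statistical protection of phloroglucinol. Benzyl ethers tolerate the silyl triflate of step 5 and are removed by neutral hydrogenolysis before the side-chain alkene is present.
- Flavonoid numbering is used (O1, C2, C3, C4, C4a, C5 to C8, C8a; ring B positions primed).

**Route**

Step 1
Reactants: 1 3,5-bis(benzyloxy)phenol
Product: 2 3,5-bis(benzyloxy)-2-iodophenol
Conditions: NIS (1.0 equiv), CH2Cl2, −20 °C to 0 °C, dark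
Reagents that add atoms: N-iodosuccinimide, O=C1CCC(=O)N1I
Why: Electrophilic aromatic iodination, in which the site ortho to the free hydroxyl is less crowded than the position flanked by two benzyloxy groups, so one equivalent of NIS at low temperature should give mainly the 2-iodide, any 4-iodo isomer being removed by chromatography.

Step 2
Reactants: 3 4-(benzyloxy)benzaldehyde
Product: 4 1-(benzyloxy)-4-ethynylbenzene
Conditions: dimethyl (1-diazo-2-oxopropyl)phosphonate, K2CO3, MeOH, rt
Reagents that add atoms: dimethyl (1-diazo-2-oxopropyl)phosphonate, COP(=O)(OC)C(=[N+]=[N-])C(C)=O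
Why: Ohira–Bestmann (Seyferth–Gilbert) homologation, in which methanolysis of the reagent gives the diazomethylphosphonate anion that olefinates the aldehyde to a diazoalkene, which loses N2 and rearranges to the terminal alkyne without touching the benzyl ether.

Step 3
Reactants: 2 3,5-bis(benzyloxy)-2-iodophenol; 4 1-(benzyloxy)-4-ethynylbenzene; 5 carbon monoxide
Product: 8 5,7-bis(benzyloxy)-2-[4-(benzyloxy)phenyl]-4H-chromen-4-one, via ortho-hydroxyaryl ynone 6 (not isolated), via diethylamino enone 7 (not isolated)
Conditions: PdCl2(dppf) (5 mol%), CO (20 atm), Et2NH, 120 °C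
Reagents that add atoms: none
Why: PdCl2(dppf) is reduced in the flask to zerovalent palladium, which inserts into the C–I bond of 2; CO insertion gives an aroylpalladium iodide that couples with the amine-deprotonated alkyne 4 and reductively eliminates ynone 6, forming C4a–C4 and C4–C3. Diethylamine then adds to the ynone to give enaminone 7, and the neighbouring phenol attacks C2 and expels the amine, forming O1–C2. The closest known reaction type is the palladium-catalysed carbonylative coupling of ortho-iodophenols with terminal arylacetylenes in a secondary amine, that is a copper-free carbonylative Sonogashira coupling followed by oxa-Michael addition–elimination. Ring C, the only ring formed, closes in the 6-endo mode and no stereocenter is created. The step needs 6-endo closure to the flavone rather than 5-exo closure to the aurone, and this is secured by the enaminone, whose only electrophilic carbon is C2; it also needs carbonylation to outrun direct alkynylation and amide formation, which the CO pressure, the absence of copper, the fast acyl migration of the electron-rich aryl group and the chelating dppf ligand are chosen to secure.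

Step 4
Reactants: 8 5,7-bis(benzyloxy)-2-[4-(benzyloxy)phenyl]-4H-chromen-4-one
Product: 10 (2S)-5,7-bis(benzyloxy)-2-[4-(benzyloxy)phenyl]-2,3-dihydro-4H-chromen-4-one, via diethoxymethylsilyl enol ether 9 (not isolated)
Conditions: Cu(OAc)2 (5 mol%), (S)-DTBM-SEGPHOS (5.5 mol%), (EtO)2MeSiH (3 equiv), toluene, 0 °C to rt; then 1 M HCl, THF, 0 °C
Reagents that add atoms: none
Why: Copper hydride-catalysed asymmetric conjugate reduction (1,4-hydrosilylation), in which the ligated Cu–H adds hydride to C2 of the chromone enone on the enantiotopic face selected by the chiral bisphosphine (setting C2 as S), and σ-bond metathesis with the silane holds the product as silyl enol ether 9, which shields C4 from 1,2-reduction until mild acid releases the ketone without base-induced ring opening.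

Step 5
Reactants: 10 (2S)-5,7-bis(benzyloxy)-2-[4-(benzyloxy)phenyl]-2,3-dihydro-4H-chromen-4-one
Product: 14 (2R,3R)-5,7-bis(benzyloxy)-2-[4-(benzyloxy)phenyl]-3-hydroxy-2,3-dihydro-4H-chromen-4-one, via trimethylsilyl enol ether 11 (not isolated), via silyloxy epoxide 12 (not isolated), via 3-O-trimethylsilyl ketone 13 (not isolated)
Conditions: TMSOTf, Et3N, CH2Cl2, 0 °C; cold NaHCO3 wash; then mCPBA, CH2Cl2, −20 °C; then 1 M HCl, THF, rt
Reagents that add atoms: mCPBA, OOC(=O)c1cccc(Cl)c1
Why: Rubottom oxidation, in which soft enolisation avoids a free enolate (and so the retro-oxa-Michael ring opening that would racemise C2), mCPBA epoxidises the enol ether on the face opposite the C2 aryl group, and epoxide opening with 1,4-silyl shift followed by desilylation gives the 3-hydroxy ketone with H2 and H3 trans, which fixes C3 as R.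

Step 6
Reactants: 14 (2R,3R)-5,7-bis(benzyloxy)-2-[4-(benzyloxy)phenyl]-3-hydroxy-2,3-dihydro-4H-chromen-4-one
Product: 15 (2R,3R)-3,5,7-trihydroxy-2-(4-hydroxyphenyl)-2,3-dihydro-4H-chromen-4-one [(+)-aromadendrin]
Conditions: H2 (1 atm), 10% Pd/C, EtOAc–MeOH, rt
Reagents that add atoms: none
Why: Catalytic hydrogenolysis of the three aryl benzyl ethers, a neutral deprotection under which the C4 ketone and the C2–O1 bond of dihydroflavonols normally survive at one atmosphere and neither C2 nor C3 can epimerise; it is placed before the side-chain alkene enters.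

Step 7
Reactants: 16 1-chloro-3-methylbut-2-ene (prenyl chloride)
Product: 17 (2E)-4-chloro-2-methylbut-2-en-1-ol
Conditions: SeO2 (0.3 equiv), t-BuOOH (2 equiv), CH2Cl2, rt
Reagents that add atoms: selenium dioxide SeO2, O=[Se]=O (catalytic oxygen carrier); tert-butyl hydroperoxide, CC(C)(C)OO (terminal oxygen source)
Why: Allylic oxidation by SeO2 (ene reaction followed by [2,3]-sigmatropic shift) with t-BuOOH as terminal oxidant, which in gem-dimethyl olefins oxidises the methyl group trans to the chain and should therefore give the E allylic alcohol, the allylic chloride being a spectator.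

Step 8
Reactants: 15 (2R,3R)-3,5,7-trihydroxy-2-(4-hydroxyphenyl)-2,3-dihydro-4H-chromen-4-one; 17 (2E)-4-chloro-2-methylbut-2-en-1-ol
Product: 18 (2R,3R)-3,5-dihydroxy-7-{[(2E)-4-hydroxy-3-methylbut-2-en-1-yl]oxy}-2-(4-hydroxyphenyl)-2,3-dihydro-4H-chromen-4-one
Conditions: K2CO3 (1.1 equiv), NaI (10 mol%), DMF, rt, under argon
Reagents that add atoms: none
Why: Williamson etherification by SN2 displacement at the primary allylic chloride, in which the 7-hydroxyl (para to the C4 carbonyl) is the most acidic OH of 15, the 5-hydroxyl is tied up in a hydrogen bond to C4=O, the 4'-phenol is markedly less acidic and neither the 3-OH nor the primary OH of 17 is deprotonated by carbonate, so one equivalent of base at room temperature should alkylate O7 alone and leave C2, C3 and the E double bond untouched.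

**Compound list**

1 | 3,5-bis(benzyloxy)phenol | Oc1cc(OCc2ccccc2)cc(OCc2ccccc2)c1 | starting material
2 | 3,5-bis(benzyloxy)-2-iodophenol | Oc1cc(OCc2ccccc2)cc(OCc2ccccc2)c1I | intermediate
3 | 4-(benzyloxy)benzaldehyde | O=Cc1ccc(OCc2ccccc2)cc1 | starting material
4 | 1-(benzyloxy)-4-ethynylbenzene | C#Cc1ccc(OCc2ccccc2)cc1 | intermediate
5 | carbon monoxide | [C-]#[O+] | starting material
6 | 1-[2,4-bis(benzyloxy)-6-hydroxyphenyl]-3-[4-(benzyloxy)phenyl]prop-2-yn-1-one | O=C(C#Cc1ccc(OCc2ccccc2)cc1)c1c(O)cc(OCc2ccccc2)cc1OCc1ccccc1 | intermediate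
7 | (2E)-1-[2,4-bis(benzyloxy)-6-hydroxyphenyl]-3-[4-(benzyloxy)phenyl]-3-(diethylamino)prop-2-en-1-one (drawn E; the geometry is lost on ring closure) | CCN(CC)/C(=C/C(=O)c1c(O)cc(OCc2ccccc2)cc1OCc1ccccc1)c1ccc(OCc2ccccc2)cc1 | intermediate
8 | 5,7-bis(benzyloxy)-2-[4-(benzyloxy)phenyl]-4H-chromen-4-one (apigenin tribenzyl ether) | O=c1cc(-c2ccc(OCc3ccccc3)cc2)oc2cc(OCc3ccccc3)cc(OCc3ccccc3)c12 | intermediate
9 | (2S)-5,7-bis(benzyloxy)-2-[4-(benzyloxy)phenyl]-4-{[diethoxy(methyl)silyl]oxy}-2H-chromene | C(Oc1cc(OCc2ccccc2)c2c(c1)O[C@H](c1ccc(OCc3ccccc3)cc1)C=C2O[Si](C)(OCC)OCC)c1ccccc1 | intermediate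
10 | (2S)-5,7-bis(benzyloxy)-2-[4-(benzyloxy)phenyl]-2,3-dihydro-4H-chromen-4-one (naringenin tribenzyl ether) | C(Oc1cc(OCc2ccccc2)c2c(c1)O[C@H](c1ccc(OCc3ccccc3)cc1)CC2=O)c1ccccc1 | intermediate
11 | (2S)-5,7-bis(benzyloxy)-2-[4-(benzyloxy)phenyl]-4-[(trimethylsilyl)oxy]-2H-chromene | C(Oc1cc(OCc2ccccc2)c2c(c1)O[C@H](c1ccc(OCc3ccccc3)cc1)C=C2O[Si](C)(C)C)c1ccccc1 | intermediate
12 | (2R,3R,4R)-5,7-bis(benzyloxy)-2-[4-(benzyloxy)phenyl]-3,4-epoxy-4-[(trimethylsilyl)oxy]chromane, oxirane oxygen anti to the C2 aryl group | C(Oc1cc(OCc2ccccc2)c2c(c1)O[C@H](c1ccc(OCc3ccccc3)cc1)[C@H]3O[C@@]23O[Si](C)(C)C)c1ccccc1 | intermediate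
13 | (2R,3R)-5,7-bis(benzyloxy)-2-[4-(benzyloxy)phenyl]-3-[(trimethylsilyl)oxy]-2,3-dihydro-4H-chromen-4-one | C(Oc1cc(OCc2ccccc2)c2c(c1)O[C@H](c1ccc(OCc3ccccc3)cc1)[C@@H](O[Si](C)(C)C)C2=O)c1ccccc1 | intermediate
14 | (2R,3R)-5,7-bis(benzyloxy)-2-[4-(benzyloxy)phenyl]-3-hydroxy-2,3-dihydro-4H-chromen-4-one (2,3-trans) | C(Oc1cc(OCc2ccccc2)c2c(c1)O[C@H](c1ccc(OCc3ccccc3)cc1)[C@@H](O)C2=O)c1ccccc1 | intermediate
15 | (2R,3R)-3,5,7-trihydroxy-2-(4-hydroxyphenyl)-2,3-dihydro-4H-chromen-4-one [(+)-aromadendrin] | Oc1cc(O)c2c(c1)O[C@H](c1ccc(O)cc1)[C@@H](O)C2=O | intermediate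
16 | 1-chloro-3-methylbut-2-ene (prenyl chloride) | CC(C)=CCCl | starting material
17 | (2E)-4-chloro-2-methylbut-2-en-1-ol | C/C(=C\CCl)CO | intermediate
18 | (2R,3R)-3,5-dihydroxy-7-{[(2E)-4-hydroxy-3-methylbut-2-en-1-yl]oxy}-2-(4-hydroxyphenyl)-2,3-dihydro-4H-chromen-4-one | C/C(=C\COc1cc(O)c2c(c1)O[C@H](c1ccc(O)cc1)[C@@H](O)C2=O)CO | target

**Step count**

Total: 8 steps. Longest linear sequence: 6 steps (steps 1, 3, 4, 5, 6 and 8, from compound 1 to compound 18).

**Steps most likely to fail, with fallbacks**

Step 3. The C–I bond of 2 is flanked by two oxygen substituents and sits on a very electron-rich ring, so oxidative addition may be slow. The aroylpalladium intermediate may then be captured by diethylamine as an amide, or the alkyne may couple without CO and cyclise to a 2-arylbenzofuran. The fallback builds ring C by the chalcone route. It sets out from aldehyde 3, which would be condensed (KOH, EtOH, Claisen–Schmidt) with 1-[2,4-bis(benzyloxy)-6-hydroxyphenyl]ethanone F1, a catalogue compound otherwise made by dibenzylation of 2,4,6-trihydroxyacetophenone. This should give (2E)-1-[2,4-bis(benzyloxy)-6-hydroxyphenyl]-3-[4-(benzyloxy)phenyl]prop-2-en-1-one F2. Oxidative cyclisation of this 2'-hydroxychalcone with catalytic I2 in DMSO at 130 °C would close ring C, and the route is rejoined at flavone 8.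

Step 4. Hydride transfer to a β-aryl-β-aryloxy enone carrying three donor groups may be sluggish and poorly face-selective, and over-reduction at C4 or ring opening of the copper enolate may compete. The fallback sets out from flavone 8 and replaces conjugate hydride delivery by asymmetric hydrogenation of both C2=C3 and C4=O. The catalyst would be a chiral ruthenium N-heterocyclic carbene complex made from [Ru(cod)(2-methylallyl)2], the imidazolinium salt SINpEt·HBF4 (the enantiomer leading to the 2S series) and KOt-Bu, under H2 pressure in toluene. This should give the cis alcohol (2S,4S)-5,7-bis(benzyloxy)-2-[4-(benzyloxy)phenyl]-3,4-dihydro-2H-chromen-4-ol F3. Oxidation of the C4 carbinol with Dess–Martin periodinane in CH2Cl2 returns to (2S)-flavanone 10.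

Step 8. Alkylation may spread to the 4'-phenol or occur twice. The carbonate may also open ring C by a retro-oxa-Michael reaction, with loss of the C2/C3 configuration, or promote air oxidation to the flavonol. The fallback uses a neutral Mitsunobu etherification, in which only the most acidic hydroxyl (O7) is a competent pronucleophile. It sets out from 15 and 17. Chloro alcohol 17 would be silylated (TBSCl, imidazole, CH2Cl2) to tert-butyl{[(2E)-4-chloro-2-methylbut-2-en-1-yl]oxy}dimethylsilane F4. The chloride would be displaced with KOAc in DMF to give (2E)-4-{[tert-butyl(dimethyl)silyl]oxy}-3-methylbut-2-en-1-yl acetate F5. Methanolysis (K2CO3, MeOH) would give (2E)-4-{[tert-butyl(dimethyl)silyl]oxy}-3-methylbut-2-en-1-ol F6. Coupling of F6 with 15 (PPh3, DIAD, THF, 0 °C) should give (2R,3R)-7-{[(2E)-4-{[tert-butyl(dimethyl)silyl]oxy}-3-methylbut-2-en-1-yl]oxy}-3,5-dihydroxy-2-(4-hydroxyphenyl)-2,3-dihydro-4H-chromen-4-one F7. HF·pyridine in THF would then remove the silyl group and arrive at target 18.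

**Further compounds**

F1 | step 3 | 1-[2,4-bis(benzyloxy)-6-hydroxyphenyl]ethanone | CC(=O)c1c(O)cc(OCc2ccccc2)cc1OCc1ccccc1
F2 | step 3 | (2E)-1-[2,4-bis(benzyloxy)-6-hydroxyphenyl]-3-[4-(benzyloxy)phenyl]prop-2-en-1-one | O=C(/C=C/c1ccc(OCc2ccccc2)cc1)c1c(O)cc(OCc2ccccc2)cc1OCc1ccccc1
F3 | step 4 | (2S,4S)-5,7-bis(benzyloxy)-2-[4-(benzyloxy)phenyl]-3,4-dihydro-2H-chromen-4-ol | C(Oc1cc(OCc2ccccc2)c2c(c1)O[C@H](c1ccc(OCc3ccccc3)cc1)C[C@@H]2O)c1ccccc1
F4 | step 8 | tert-butyl{[(2E)-4-chloro-2-methylbut-2-en-1-yl]oxy}dimethylsilane | C/C(=C\CCl)CO[Si](C)(C)C(C)(C)C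
F5 | step 8 | (2E)-4-{[tert-butyl(dimethyl)silyl]oxy}-3-methylbut-2-en-1-yl acetate | C/C(=C\COC(C)=O)CO[Si](C)(C)C(C)(C)C
F6 | step 8 | (2E)-4-{[tert-butyl(dimethyl)silyl]oxy}-3-methylbut-2-en-1-ol | C/C(=C\CO)CO[Si](C)(C)C(C)(C)C
F7 | step 8 | (2R,3R)-7-{[(2E)-4-{[tert-butyl(dimethyl)silyl]oxy}-3-methylbut-2-en-1-yl]oxy}-3,5-dihydroxy-2-(4-hydroxyphenyl)-2,3-dihydro-4H-chromen-4-one | C/C(=C\COc1cc(O)c2c(c1)O[C@H](c1ccc(O)cc1)[C@@H](O)C2=O)CO[Si](C)(C)C(C)(C)C
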